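**Retrosynthetic overview**
1. The ester C–O bond is made last by acylating the free C8 carbinol; the isopropyl group and the C8 hydrogen come from convex-face additions to a bicyclic dienedione.
2. The dienedione comes from a cis-fused ketol; its seven-membered ring is closed onto the existing cyclopentanone by a samarium-enolate aldol of an α,β-epoxy ketone that carries a Z-enal side chain.
3. The epoxy ketone comes from a tetrasubstituted cyclopentenone by catalytic asymmetric nucleophilic epoxidation; this C–O bond formation creates the tertiary carbinol centre that relays to all other centres.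
4. The cyclopentenone comes from 3-bromo-2-methylcyclopent-2-enone and (Z)-3-methylpenta-2,4-dien-1-ol by B-alkyl Suzuki coupling.
5. Ring order: the five-membered ring is bought (2-methylcyclopentane-1,3-dione); the seven-membered ring is formed second.

Assumption: the aldol ring closure is drawn as giving the 8S carbinol; the 8R epimer behaves identically because C8 is planarised and then re-set later.

**Step 1**
Reactants: 1 2-methylcyclopentane-1,3-dione
Product: 2 3-bromo-2-methylcyclopent-2-en-1-one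
Conditions: PPh3, Br2, Et3N, CH2Cl2, 0 °C → rt
Reagents that add atoms: bromine, BrBr (transferred as Ph3PBr2 formed in the flask)
Why: Appel-type activation of the enol by Ph3PBr2 and addition–elimination of bromide gives the β-bromoenone; no stereocentre is involved.

**Step 2**
Reactants: 3 (2Z)-3-methylpent-2-en-4-yn-1-ol
Product: 4 (2Z)-3-methylpenta-2,4-dien-1-ol
Conditions: H2 (1 atm), Pd/CaCO3 poisoned with Pb(OAc)2, quinoline, EtOAc, 0 °C
Reagents that add atoms: none
Why: Lindlar semihydrogenation stops the terminal alkyne at the vinyl group and leaves the Z trisubstituted olefin, the future ring olefin, untouched.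

**Step 3**
Reactants: 4 (2Z)-3-methylpenta-2,4-dien-1-ol; 2 3-bromo-2-methylcyclopent-2-en-1-one
Product: 6 3-[(3Z)-5-hydroxy-3-methylpent-3-en-1-yl]-2-methylcyclopent-2-en-1-one, via bis(9-BBN) adduct 5 (not isolated)
Conditions: 9-BBN (2.1 equiv), THF, 0 °C → rt; then 2, PdCl2(dppf) (5 mol %), aq. K3PO4, DMF, rt
Reagents that add atoms: 9-borabicyclo[3.3.1]nonane, B1C2CCCC1CCC2 (boron is carried only by 5)
Why: Anti-Markovnikov hydroboration of the terminal vinyl group followed by B-alkyl Suzuki–Miyaura coupling with the β-bromoenone forms the sp3–sp2 bond with retention of the Z olefin.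

**Step 4**
Reactants: 6 3-[(3Z)-5-hydroxy-3-methylpent-3-en-1-yl]-2-methylcyclopent-2-en-1-one
Product: 7 (1S,5S)-5-[(3Z)-5-hydroxy-3-methylpent-3-en-1-yl]-1-methyl-6-oxabicyclo[3.1.0]hexan-2-one
Conditions: H2O2 (50% aq., 3 equiv), 9-amino(9-deoxy)epiquinidine·2CF3CO2H or 9-amino(9-deoxy)epiquinine·2CF3CO2H (20 mol %; the pseudoenantiomer that gives the 1S,5S epoxide), dioxane, 40 °C
Reagents that add atoms: hydrogen peroxide, OO
Why: Proposed new method: iminium-catalysed Weitz–Scheffer epoxidation, so far shown for di- and trisubstituted cyclic enones, is applied to a tetrasubstituted 2,3-dialkylcyclopent-2-enone; the primary amine condenses with the hindered ketone, the protonated quinuclidine hydrogen-bonds H2O2 and delivers hydroperoxide to the Si face of C3 of the iminium ion, and the electron-rich enamine closes onto the O–O bond, setting both fully substituted C–O centres (1S,5S) under catalyst control while the non-electrophilic side-chain olefin is untouched; the facial sense is to be established on the first run, the two pseudoenantiomers directing hydroperoxide to opposite faces; closest known reaction: primary-amine-salt-catalysed asymmetric epoxidation of cyclic enones with H2O2.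

**Step 5**
Reactants: 7 (1S,5S)-5-[(3Z)-5-hydroxy-3-methylpent-3-en-1-yl]-1-methyl-6-oxabicyclo[3.1.0]hexan-2-one
Product: 8 (2Z)-3-methyl-5-[(1S,5S)-5-methyl-4-oxo-6-oxabicyclo[3.1.0]hexan-1-yl]pent-2-enal
Conditions: MnO2 (15 equiv), CH2Cl2, rt
Reagents that add atoms: none
Why: MnO2 oxidation is selective for the allylic primary alcohol, gives the Z enal without isomerisation and leaves the epoxy ketone intact.

**Step 6**
Reactants: 8 (2Z)-3-methyl-5-[(1S,5S)-5-methyl-4-oxo-6-oxabicyclo[3.1.0]hexan-1-yl]pent-2-enal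
Product: 10 (3aS,8S,8aR)-3a,8-dihydroxy-6,8a-dimethyl-2,3,3a,4,5,8-hexahydroazulen-1(8aH)-one, via samarium enolate 9 (not isolated)
Conditions: SmI2 (2.2 equiv) added to 8 (0.005 M), THF, −78 → −40 °C; pH 7 phosphate buffer
Reagents that add atoms: samarium diiodide, I[Sm]I (samarium and iodine are carried only by 9)
Why: Reductive opening of the α,β-epoxy ketone by two electron transfers gives a trivalent samarium enolate/alkoxide that closes the seven-membered ring by intramolecular aldol (samarium Reformatsky-type) addition to the enal; the tether sits on the face opposite the C3a–O bond and can reach the enolate carbon only from that face, so the fusion is cis with methyl syn to the tertiary hydroxyl, and the C8 configuration is immaterial.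

**Step 7**
Reactants: 10 (3aS,8S,8aR)-3a,8-dihydroxy-6,8a-dimethyl-2,3,3a,4,5,8-hexahydroazulen-1(8aH)-one
Product: 12 (3aS,8aR)-3a-hydroxy-6,8a-dimethyl-3a,4,5,8a-tetrahydroazulene-1,8-dione, via diketone 11 (not isolated)
Conditions: IBX (1.2 equiv), DMSO, rt; then IBX·4-methoxypyridine N-oxide (1.6 equiv), rt
Reagents that add atoms: none
Why: IBX oxidises the allylic alcohol to the enone and then dehydrogenates the only enolisable position of the cyclopentanone (Nicolaou IBX dehydrogenation); C8a is quaternary, so no stereocentre is at risk and both C8 epimers converge.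

**Step 8**
Reactants: 12 (3aS,8aR)-3a-hydroxy-6,8a-dimethyl-3a,4,5,8a-tetrahydroazulene-1,8-dione; 13 isopropylmagnesium chloride
Product: 15 (3R,3aS,8R,8aR)-3a,8-dihydroxy-6,8a-dimethyl-3-(propan-2-yl)-2,3,3a,4,5,8-hexahydroazulen-1(8aH)-one, via magnesium enolate 14 (not isolated)
Conditions: 13 (2.3 equiv), CuBr·SMe2 (20 mol %), THF, −78 °C; then i-Bu2AlH (2.0 equiv), −78 °C; aq. KNaC4H4O6
Reagents that add atoms: isopropylmagnesium chloride, CC(C)[Mg]Cl (magnesium and chlorine are carried only by 14)
Why: Copper-catalysed conjugate addition goes to the less substituted cyclopentenone on the convex face, syn to the angular alkoxide and methyl, and sets C3; the resulting magnesium enolate masks the five-ring ketone while alkoxide-bound i-Bu2AlH delivers hydride to the same convex face of the seven-ring ketone (1,2-reduction), giving the 8R carbinol anti to the tertiary hydroxyl.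

**Step 9**
Reactants: 15 (3R,3aS,8R,8aR)-3a,8-dihydroxy-6,8a-dimethyl-3-(propan-2-yl)-2,3,3a,4,5,8-hexahydroazulen-1(8aH)-one; 16 4-methoxybenzoyl chloride
Product: 17 (1R,3aR,4R,8aS)-8a-hydroxy-3a,6-dimethyl-3-oxo-1-(propan-2-yl)-1,2,3,3a,4,7,8,8a-octahydroazulen-4-yl 4-methoxybenzoate
Conditions: 16 (1.5 equiv), Et3N, DMAP (20 mol %), CH2Cl2, 0 °C → rt
Reagents that add atoms: 4-methoxybenzoyl chloride, COc1ccc(cc1)C(Cl)=O
Why: DMAP-catalysed acylation esterifies the secondary allylic alcohol only, the ring-fusion tertiary alcohol being too hindered, and touches no stereocentre.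

**Compound list**
1 | 2-methylcyclopentane-1,3-dione | CC1C(=O)CCC1=O | starting material
2 | 3-bromo-2-methylcyclopent-2-en-1-one | CC1=C(Br)CCC1=O | intermediate
3 | (2Z)-3-methylpent-2-en-4-yn-1-ol | C#C/C(C)=C\CO | starting material
4 | (2Z)-3-methylpenta-2,4-dien-1-ol | C=C/C(C)=C\CO | intermediate
5 | 9-[(3Z)-5-(9-borabicyclo[3.3.1]nonan-9-yloxy)-3-methylpent-3-en-1-yl]-9-borabicyclo[3.3.1]nonane | C/C(CCB1C2CCCC1CCC2)=C/COB1C2CCCC1CCC2 | intermediate
6 | 3-[(3Z)-5-hydroxy-3-methylpent-3-en-1-yl]-2-methylcyclopent-2-en-1-one | CC1=C(CC/C(C)=C\CO)CCC1=O | intermediate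
7 | (1S,5S)-5-[(3Z)-5-hydroxy-3-methylpent-3-en-1-yl]-1-methyl-6-oxabicyclo[3.1.0]hexan-2-one | C[C@]12O[C@@]1(CC/C(C)=C\CO)CCC2=O | intermediate
8 | (2Z)-3-methyl-5-[(1S,5S)-5-methyl-4-oxo-6-oxabicyclo[3.1.0]hexan-1-yl]pent-2-enal | C[C@]12O[C@@]1(CC/C(C)=C\C=O)CCC2=O | intermediate
9 | bis(diiodosamarium) salt of (3S)-3-hydroxy-2-methyl-3-[(3Z)-3-methyl-5-oxopent-3-en-1-yl]cyclopent-1-en-1-ol (enolate and alkoxide) | CC1=C(O[Sm](I)I)CC[C@@]1(O[Sm](I)I)CC/C(C)=C\C=O | intermediate
10 | (3aS,8S,8aR)-3a,8-dihydroxy-6,8a-dimethyl-2,3,3a,4,5,8-hexahydroazulen-1(8aH)-one | O[C@H]1C=C(C)CC[C@]2(O)CCC(=O)[C@]12C | intermediate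
11 | (3aS,8aR)-3a-hydroxy-6,8a-dimethyl-2,3,3a,4,5,8a-hexahydroazulene-1,8-dione | O=C1C=C(C)CC[C@]2(O)CCC(=O)[C@]12C | intermediate
12 | (3aS,8aR)-3a-hydroxy-6,8a-dimethyl-3a,4,5,8a-tetrahydroazulene-1,8-dione | O=C1C=C(C)CC[C@]2(O)C=CC(=O)[C@]12C | intermediate
13 | isopropylmagnesium chloride | CC(C)[Mg]Cl | starting material
14 | bis(chloromagnesium) salt of (3S,3aS,8aS)-1,3a-dihydroxy-6,8a-dimethyl-3-(propan-2-yl)-3,3a,4,5-tetrahydroazulen-8(8aH)-one (enolate and alkoxide) | O=C1C=C(C)CC[C@]2(O[Mg]Cl)[C@@H](C(C)C)C=C(O[Mg]Cl)[C@]12C | intermediate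
15 | (3R,3aS,8R,8aR)-3a,8-dihydroxy-6,8a-dimethyl-3-(propan-2-yl)-2,3,3a,4,5,8-hexahydroazulen-1(8aH)-one | O[C@@H]1C=C(C)CC[C@]2(O)[C@@H](C(C)C)CC(=O)[C@]12C | intermediate
16 | 4-methoxybenzoyl chloride | COc1ccc(cc1)C(Cl)=O | starting material
17 | (1R,3aR,4R,8aS)-8a-hydroxy-3a,6-dimethyl-3-oxo-1-(propan-2-yl)-1,2,3,3a,4,7,8,8a-octahydroazulen-4-yl 4-methoxybenzoate | COc1ccc(C(=O)O[C@@H]2C=C(C)CC[C@]3(O)[C@@H](C(C)C)CC(=O)[C@]23C)cc1 | target

**Totals**
Total steps: 9. Longest linear sequence: 8 steps (1 → 2 → 6 → 7 → 8 → 10 → 12 → 15 → 17, or equally from 3 via 4).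

**Steps most likely to fail**

Step 4 (the proposed new epoxidation). The hindered ketone may not form the iminium ion, may go to a dienamine, or may give low ee. The fallback uses known chemistry, sets out from 6 and comes back at 7. TBSCl/imidazole gives the tert-butyldimethylsilyl ether F1. Corey–Bakshi–Shibata reduction with (S)-2-methyl-CBS-oxazaborolidine and BH3·SMe2 gives the (1R)-cyclopentenol F2. Hydroxyl-directed epoxidation with VO(acac)2/t-BuOOH gives the syn epoxy alcohol F3. Dess–Martin periodinane gives the epoxy ketone silyl ether F4, and Bu4NF/AcOH returns 7.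

Step 6 (reductive aldol ring closure). SmI2 may reduce the enal, or the seven-membered closure may lose to protonation and oligomerisation. The fallback closes the ring by olefin metathesis instead; it sets out from 7 and comes back at 10. Et3SiCl/imidazole gives the triethylsilyl ether F5. SmI2 in the presence of acrolein gives, by intermolecular aldol, the 1-hydroxyallyl ketol F6. The aldehyde is expected to add anti to the solvated samarium alkoxide, on the side-chain face; this facial sense is the weak point of the fallback. Ring-closing metathesis with RuCl2(H2IMes)(PCy3)(=CHPh) (second-generation Grubbs catalyst) in CH2Cl2 at 40 °C joins the vinyl group to the trisubstituted olefin, expels the silyloxy-bearing terminus and gives 10 directly.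

Step 8 (one-pot conjugate addition and reduction). The tertiary alkoxide flanked by two carbonyls may fragment by retro-aldol or add across the ring to the cycloheptenone, and the hydride may not spare the five-ring carbonyl. The fallback isolates a masked ketone; it sets out from 12 and comes back at 15. The same copper-catalysed addition of 13 is run and the enolate is trapped with Et3SiCl to give the triethylsilyl enol ether F7. Reduction of the seven-ring ketone with i-Bu2AlH in CH2Cl2 at −78 °C gives the alcohol F8, and Bu4NF/AcOH cleaves the enol ether to 15.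

**Further compounds**
F1 | step 4 | 3-[(3Z)-5-[(tert-butyldimethylsilyl)oxy]-3-methylpent-3-en-1-yl]-2-methylcyclopent-2-en-1-one | CC1=C(CC/C(C)=C\CO[Si](C)(C)C(C)(C)C)CCC1=O
F2 | step 4 | (1R)-3-[(3Z)-5-[(tert-butyldimethylsilyl)oxy]-3-methylpent-3-en-1-yl]-2-methylcyclopent-2-en-1-ol | CC1=C(CC/C(C)=C\CO[Si](C)(C)C(C)(C)C)CC[C@H]1O
F3 | step 4 | (1R,2R,5S)-5-[(3Z)-5-[(tert-butyldimethylsilyl)oxy]-3-methylpent-3-en-1-yl]-1-methyl-6-oxabicyclo[3.1.0]hexan-2-ol | C[C@]12O[C@@]1(CC/C(C)=C\CO[Si](C)(C)C(C)(C)C)CC[C@H]2O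
F4 | step 4 | (1S,5S)-5-[(3Z)-5-[(tert-butyldimethylsilyl)oxy]-3-methylpent-3-en-1-yl]-1-methyl-6-oxabicyclo[3.1.0]hexan-2-one | C[C@]12O[C@@]1(CC/C(C)=C\CO[Si](C)(C)C(C)(C)C)CCC2=O
F5 | step 6 | (1S,5S)-1-methyl-5-[(3Z)-3-methyl-5-[(triethylsilyl)oxy]pent-3-en-1-yl]-6-oxabicyclo[3.1.0]hexan-2-one | C[C@]12O[C@@]1(CC/C(C)=C\CO[Si](CC)(CC)CC)CCC2=O
F6 | step 6 | (2R,3S)-3-hydroxy-2-[(1S)-1-hydroxyprop-2-en-1-yl]-2-methyl-3-[(3Z)-3-methyl-5-[(triethylsilyl)oxy]pent-3-en-1-yl]cyclopentan-1-one | C=C[C@H](O)[C@@]1(C)C(=O)CC[C@@]1(O)CC/C(C)=C\CO[Si](CC)(CC)CC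
F7 | step 8 | (3S,3aS,8aR)-3a-hydroxy-6,8a-dimethyl-3-(propan-2-yl)-1-[(triethylsilyl)oxy]-3,3a,4,5-tetrahydroazulen-8(8aH)-one | O=C1C=C(C)CC[C@]2(O)[C@@H](C(C)C)C=C(O[Si](CC)(CC)CC)[C@]12C
F8 | step 8 | (3S,3aS,8R,8aR)-6,8a-dimethyl-3-(propan-2-yl)-1-[(triethylsilyl)oxy]-3,3a,4,5,8,8a-hexahydroazulene-3a,8-diol | O[C@@H]1C=C(C)CC[C@]2(O)[C@@H](C(C)C)C=C(O[Si](CC)(CC)CC)[C@]12C
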